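A unit of exposure, E, is what cuts the Int left by the factor e, so E = ln(Int charged / Int left). E is the rate constant of Int + Rgt times the Rgt present, summed over the time, so it should grow with the Rgt charged.

| setting | green | blue | gamma | theta |
|---|---|---|---|---|
| Int | 0.050 M | 0.050 M | 0.050 M | 0.050 M |
| Rgt | 0.078 M | 0.14 M | 0.0650 M | 0.0980 M |
| Lvg | 0.25 M | 0.25 M | 0.250 M | 0.250 M |
| remark | run made earlier | run made earlier |  |  |
| time |  |  | 4.0 min | 4.0 min |

- green (time / s: Int / %, Int2 / %): 15.0: 75, 22; 40.0: 55, 23; 80.0: 45, 21; 120: 43, 18
- blue (time / s: Int / %, Int2 / %): 10.0: 67, 20; 20.0: 48, 21; 50.0: 30, 18; 120: 18, 13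

(readings scatter by 1.5 percentage points)

- what is said of Lvg includes Lvg.Rgt
- what was read earlier has a scatter of 1.5 percentage points, one standard deviation
- candidate steps: Int + Rgt -> Lvg + Int2; Int2 + Rgt -> Lvg + Int3; Lvg + Rgt <-> Lvg.Rgt; Rgt -> Ofp; Lvg -> Lvg2

- part of the Int that has reacted at the end, gamma
- part of the Int that has reacted at the end, theta
- what raising the concentration of Rgt from its lowest to its highest value here does to the part of the Int that has reacted (changes below 5 percentage points count as none) (it rises / it falls / no change)

Green's Int has nearly stopped at 120 s, while blue's is still falling, so blue's exposure is read while it still grows. Green, blue, gamma and theta share Int at 0.050 M and Lvg at 0.250 M; with these held, try E per Rgt charged as the one number: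

green: E = 0.844, ratio 10.8 L mol⁻¹

blue: E = 1.71, ratio 12.2 L mol⁻¹

The ratios differ, so one number gives a band, not a point. Gamma's Rgt charge lies nearer green's than blue's:

gamma: E = 0.703, the exposure that the green ratio gives gamma's Rgt charge; reacted 50.5 %

Theta's Rgt charge lies between those of the two runs, so both ratios are used:

theta: reacted 65.4 % to 69.9 %

This reckoning therefore has the part reacted rising from gamma to theta, by 15 percentage points at the low end of the band.

The forecast, reasoning that “Rgt must also be lost by another route”, gives 52 % for gamma and 68 % for theta: it rises.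

The flasks give 51.2 % for gamma and 67.8 % for theta: it rises, by 17 points.

    Int + Rgt → Lvg + Int2 (k = 0.481 L mol⁻¹ s⁻¹)
    Int2 + Rgt → Lvg + Int3 (k = 1.12 L mol⁻¹ s⁻¹)
    Lvg + Rgt ⇌ Lvg.Rgt, settled at all times (K = 2.60 L mol⁻¹)
    Rgt → Ofp (k = 0.0168 s⁻¹)
    Lvg → Lvg2 (k = 0.0221 s⁻¹)

Gamma's exposure comes out at 0.718 against the reckoned 0.703, with 0.013 % of its Rgt, the limiting reagent, left at 4.00 min. The neighbouring flask is gamma with 0.12 M of Int, its Rgt charge unchanged. The ratio, read at 0.050 M of Int, again gives E = 0.703 and 50.5 % reacted. That flask gives E = 0.382 and 31.7 % reacted, with 0 % of its Rgt left.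

The data stem from a simulated flask with constants of no real substance, and the scatter is random.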